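Ring B of the target (C5–C10, with the C8 methyl and the sp2 carbon C9) plus the gem-dimethyl carbon C4 is the carbon framework of (R)-carvone: its stereocentre is C5, its isopropenyl carbon C4, its carbonyl carbon C9. The plan therefore rests on cutting the C3–C4 bond of ring A. In one operation, iron-hydride hydrogen-atom transfer converts the isopropenyl group into the tertiary C4 radical, which closes ring A onto a tethered acrylate and delivers the trans-decalin with its quaternary C4. The precursor is carvone whose α'-carbon (C10) bears a methyl group cis and a 2-(methoxycarbonyl)allyl group trans to the isopropenyl group. The arene is attached later at C9 as a benzyl nucleophile.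

Key step: step 3

Numbering: drimane numbering is used (ring A = C1–C5, C10; ring B = C5–C10; C11 = benzylic carbon; arene C1'–C6', with C1' on C11). β is the face of the C10 methyl. The target is 5S, 8S (8β-methyl, axial), 10S, with an E C9=C11 bond (arene on the C8 side).

Assumption: the sulfate monoesters 27 and 28 are drawn in the acid form, as in the target SMILES. In practice they would be handled as salts and protonated only by a brief cold acidification.

Step 1
Reactants: 1 (R)-(−)-carvone; 2 iodomethane
Product: 4 (5R)-6-methylcarvone (epimer mixture at C6), via lithium dienolate 3 (not isolated)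
Conditions: LiN(i-Pr)2 (LDA), THF, −78 °C; then MeI, −78 → 0 °C
Reagents that add atoms: iodomethane 2, CI
Why: Kinetic deprotonation at the α'-CH2 gives the cross-conjugated lithium dienolate, whose SN2 methylation installs the future C10 methyl carbon; the new centre is planarised again in step 2, so its configuration does not matter.

Step 2
Reactants: 4 (5R)-6-methylcarvone; 5 methyl 2-(bromomethyl)acrylate
Product: 7 methyl 2-{[(1S,6S)-1,3-dimethyl-2-oxo-6-(prop-1-en-2-yl)cyclohex-3-en-1-yl]methyl}prop-2-enoate, via lithium enolate 6 (not isolated)
Conditions: LDA, THF/DMPU, −78 → −20 °C; then 5, −78 °C → rt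
Reagents that add atoms: methyl 2-(bromomethyl)acrylate 5, C=C(CBr)C(=O)OC
Why: Enolate alkylation with a doubly activated allylic bromide (direct or addition–elimination displacement gives the same product); the electrophile approaches the tetrasubstituted enolate on the face opposite the neighbouring isopropenyl group, so 1,2-induction from C5 sets the quaternary C10 with C1 trans and the methyl cis to C4.

Step 3
Reactants: 7 acrylate-tethered carvone
Product: 8 methyl (4aS,8aS)-4,4,7,8a-tetramethyl-8-oxo-1,2,3,4,4a,5,8,8a-octahydronaphthalene-2-carboxylate (trans-fused; epimer mixture at C2)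
Conditions: Fe(acac)3 (0.3 equiv), PhSiH3 (2.5 equiv), EtOH/(CH2OH)2, 0.02 M, 60 °C, Ar
Reagents that add atoms: none
Why: The iron hydride formed from Fe(acac)3 and PhSiH3 hands a hydrogen atom to the terminal CH2 of the isopropenyl group (Markovnikov hydrogen-atom transfer) and so generates the nucleophilic tertiary C4 radical that already carries both geminal methyl groups. This radical attacks the unsubstituted acrylate terminus C3 in a 6-endo-trig closure of ring A, after which the α-ester radical at C2 is reduced by divalent iron and protonated by ethanol; the closest known reaction type is the iron-catalysed reductive olefin coupling (a hydrogen-atom-transfer Giese addition) run intramolecularly. The alternative 5-exo attack would have to hit the fully substituted, polarity-mismatched C2 and would leave a primary radical, so the substitution pattern of the acceptor secures the 6-endo mode. No ring-fusion centre is created: C5 (from carvone) and C10 (from step 2) already hold C4 and C1 trans-diequatorial on ring B, so only the trans-decalin can form. The single new stereocentre, C2, arises from an uncontrolled protonation and is deleted in step 5. The chemoselectivity needed is hydrogen-atom transfer to the electron-rich, unhindered 1,1-disubstituted alkene in preference to the trisubstituted enone and the electron-poor acrylate, and high dilution suppresses intermolecular coupling.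

Step 4
Reactants: 8 bicyclic enone ester
Product: 9 (4aS,8aS)-4,4,7,8a-tetramethyl-8-oxo-1,2,3,4,4a,5,8,8a-octahydronaphthalene-2-carboxylic acid (C2 epimers)
Conditions: LiOH·H2O, THF/MeOH/H2O, rt; then 1 M HCl to pH 3
Reagents that add atoms: lithium hydroxide, [Li+].[OH-]
Why: Saponification of an unhindered secondary methyl ester; the enone has no base-labile stereocentre (C10 is quaternary, H5 is not acidic) and epimerisation at C2 has no consequence.

Step 5
Reactants: 9 bicyclic enone acid
Product: 11 (4aS,8aS)-2,5,5,8a-tetramethyl-4a,5,6,7,8,8a-hexahydronaphthalen-1(4H)-one, via thiohydroxamate ester 10 (not isolated)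
Conditions: 1-hydroxypyridine-2(1H)-thione, DCC, CH2Cl2, 0 °C → rt, dark; then t-BuSH, toluene, visible light, rt
Reagents that add atoms: none
Why: Barton reductive decarboxylation: the thiyl radical chain fragments the thiohydroxamate ester to CO2 and the secondary C2 radical, which takes hydrogen from t-BuSH faster than it can add to the hindered enone, so the C2 stereocentre is erased.

Step 6
Reactants: 11 bicyclic enone
Product: 12 9β-allylic alcohol (C7=C8 retained; 5α-H and 10β-methyl unchanged)
Conditions: NaBH4, CeCl3·7H2O, MeOH, 0 °C
Reagents that add atoms: none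
Why: Luche reduction gives clean 1,2-attack, with hydride arriving on the α face away from the axial C10 methyl, so the 9β (pseudo-equatorial) alcohol should prevail; C9 becomes sp2 again in step 8.

Step 7
Reactants: 12 9β-allylic alcohol
Product: 13 saturated 9β-alcohol with 8β-methyl (8α-H)
Conditions: H2 (4 bar), PtO2, EtOAc, rt
Reagents that add atoms: none
Why: Heterogeneous syn hydrogenation: the axial C10 methyl lies 1,3 to C8 over the β face, so C7=C8 can reach the platinum surface only through its α face, hydrogen is delivered to C8 from below and the methyl is pushed into the β (axial) position of the target (8S); working on the alcohol rather than the enone excludes enol-mediated equilibration to the more stable 8α epimer.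

Step 8
Reactants: 13 saturated 9β-alcohol
Product: 14 (2S,4aS,8aS)-2,5,5,8a-tetramethyloctahydronaphthalen-1(2H)-one (8β-methyl ketone)
Conditions: Dess–Martin periodinane, NaHCO3, CH2Cl2, 0 °C → rt
Reagents that add atoms: none
Why: Bicarbonate-buffered Dess–Martin oxidation is neutral and fast enough for a hindered secondary alcohol, and it should leave the epimerisable axial C8 methyl centre untouched.

Step 9
Reactants: 15 2,4,5-trihydroxybenzaldehyde
Product: 16 4,5-bis(allyloxy)-2-hydroxybenzaldehyde
Conditions: allyl bromide (2.1 equiv), K2CO3 (2.1 equiv), DMF, rt, Ar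
Reagents that add atoms: allyl bromide, C=CCBr
Why: Williamson etherification; the 2-OH is locked in a hydrogen bond to the formyl group and is the least nucleophilic oxygen, so two equivalents of allyl bromide should alkylate only the 4- and 5-hydroxyls.

Step 10
Reactants: 16 4,5-bis(allyloxy)-2-hydroxybenzaldehyde
Product: 17 4,5-bis(allyloxy)-2-{[2-(trimethylsilyl)ethoxy]methoxy}benzaldehyde
Conditions: SEMCl, i-Pr2NEt, CH2Cl2, 0 °C → rt
Reagents that add atoms: 2-(trimethylsilyl)ethoxymethyl chloride, C[Si](C)(C)CCOCCl
Why: O-alkylation of the remaining phenol with an α-chloro ether gives an acetal that tolerates organomagnesium reagents and is later removed by fluoride, orthogonally to the allyl ethers.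

Step 11
Reactants: 17 SEM-protected aldehyde
Product: 18 (4,5-bis(allyloxy)-2-{[2-(trimethylsilyl)ethoxy]methoxy}phenyl)methanol
Conditions: NaBH4, MeOH/THF, 0 °C
Reagents that add atoms: none
Why: Borohydride reduction of an aromatic aldehyde, to which the allyl ethers and the SEM acetal are inert.

Step 12
Reactants: 18 benzylic alcohol
Product: 20 1,2-bis(allyloxy)-4-(chloromethyl)-5-{[2-(trimethylsilyl)ethoxy]methoxy}benzene, via benzylic mesylate 19 (not isolated)
Conditions: MsCl, Et3N, CH2Cl2, −10 °C → rt; used at once without chromatography
Reagents that add atoms: methanesulfonyl chloride, CS(=O)(=O)Cl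
Why: Mesylation of the electron-rich benzylic alcohol is followed in the flask by chloride displacement, a base-buffered chlorination that spares the acid-sensitive SEM acetal.

Step 13
Reactants: 14 8β-methyl ketone; 20 benzylic chloride
Product: 22 tertiary alcohol (9β-OH and 9α-CH2Ar; Ar = 4,5-bis(allyloxy)-2-SEM-oxyphenyl), via benzylmagnesium chloride 21 (not isolated)
Conditions: Mg turnings, THF, 0 °C, slow addition of 20; then added to 14 and LaCl3·2LiCl, THF, 0 °C → rt; aq NH4Cl
Reagents that add atoms: none
Why: Lanthanide-promoted Grignard 1,2-addition: LaCl3·2LiCl activates the carbonyl and tempers the basicity of the benzylmagnesium reagent so that addition should outrun enolisation of the hindered ketone (keeping C8 intact), the nucleophile entering axially from the α face opposite the two β-axial methyl groups to set a C9 centre that disappears in step 14.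

Step 14
Reactants: 22 tertiary alcohol
Product: 24 (E)-C9=C11 styrene bearing the 2'-O-SEM and 4',5'-bis(allyl) ethers, via chlorosulfite ester 23 (not isolated)
Conditions: SOCl2, pyridine, CH2Cl2, −40 → 0 °C
Reagents that add atoms: none
Why: Pyridine-induced E2 dehydration: H8 is equatorial and cannot become anti-periplanar to the leaving group and C10 carries no hydrogen, so only a benzylic C11–H can be removed, and the rotamer that turns the arene away from the quaternary C10 towards C8 (whose methyl is axial and out of the alkene plane) leads to the E alkene.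

Step 15
Reactants: 24 SEM-protected styrene
Product: 25 free 2'-phenol (4',5'-bis(allyl) ether; E alkene)
Conditions: Bu4NF, THF, 50 °C; aq NH4Cl
Reagents that add atoms: none
Why: Fluoride-induced fragmentation of the SEM ether (attack at silicon with loss of ethene and formaldehyde) frees the 2'-phenol under basic conditions and avoids any acid that could add this phenol across the C9=C11 bond.

Step 16
Reactants: 25 free 2'-phenol
Product: 26 3'-formyl-2'-phenol (4',5'-bis(allyl) ether; E alkene)
Conditions: MgCl2, Et3N, (CH2O)n, THF, reflux; aq NH4Cl
Reagents that add atoms: paraformaldehyde (as formaldehyde), C=O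
Why: Casnati–Skattebøl ortho-formylation: magnesium-templated delivery of formaldehyde occurs only ortho to a free phenol, C1' is blocked so C3' is the sole site, and a second formaldehyde serves as hydride acceptor to reach the aldehyde level.

Step 17
Reactants: 26 3'-formyl-2'-phenol
Product: 27 2'-O-sulfate of 26 (4',5'-bis(allyl) ether)
Conditions: SO3·pyridine (excess), pyridine, 40 °C
Reagents that add atoms: sulfur trioxide–pyridine complex, O=S(=O)=O.c1ccncc1
Why: O-sulfation of the only free phenol; pyridine breaks the hydrogen bond to the formyl group, and because both catechol oxygens are masked the regiochemistry is fixed by protection.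

Step 18
Reactants: 27 bis(allyl) sulfate
Product: 28 target CNP0149861.1
Conditions: Pd(PPh3)4 (5 mol %), sodium p-toluenesulfinate, THF/MeOH, rt, Ar; then cold 0.1 M HCl, reversed-phase purification
Reagents that add atoms: none
Why: Tsuji–Trost-type deallylation: zerovalent palladium ionises both aryl allyl ethers to π-allyl complexes that the soft sulfinate captures under near-neutral conditions, which leave the aryl sulfate, the aldehyde and the trisubstituted alkene alone (a sulfinate is chosen because carbon-acid scavengers would condense with the aldehyde).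

Compound list
1 | (R)-(−)-carvone | CC1=CC[C@H](CC1=O)C(C)=C | starting material
2 | iodomethane | CI | starting material
3 | lithium cross-conjugated dienolate of carvone | CC1=CC[C@@H](C(C)=C)C=C1[O-].[Li+] | intermediate
4 | (5R)-2,6-dimethyl-5-(prop-1-en-2-yl)cyclohex-2-en-1-one (6-methylcarvone, C6 epimers) | CC1=CC[C@@H](C(C)=C)C(C)C1=O | intermediate
5 | methyl 2-(bromomethyl)acrylate | C=C(CBr)C(=O)OC | starting material
6 | lithium enolate of 6-methylcarvone | CC1=CC[C@@H](C(C)=C)C(C)=C1[O-].[Li+] | intermediate
7 | methyl 2-{[(1S,6S)-1,3-dimethyl-2-oxo-6-(prop-1-en-2-yl)cyclohex-3-en-1-yl]methyl}prop-2-enoate | CC1=CC[C@@H](C(C)=C)[C@](C)(CC(=C)C(=O)OC)C1=O | intermediate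
8 | methyl (4aS,8aS)-4,4,7,8a-tetramethyl-8-oxo-1,2,3,4,4a,5,8,8a-octahydronaphthalene-2-carboxylate (C2 epimers) | CC1=CC[C@H]2C(C)(C)CC(C(=O)OC)C[C@]2(C)C1=O | intermediate
9 | corresponding C2 carboxylic acid (C2 epimers) | CC1=CC[C@H]2C(C)(C)CC(C(=O)O)C[C@]2(C)C1=O | intermediate
10 | 2-thioxopyridin-1(2H)-yl ester of 9 (Barton ester) | CC1=CC[C@H]2C(C)(C)CC(C(=O)ON3C=CC=CC3=S)C[C@]2(C)C1=O | intermediate
11 | (4aS,8aS)-2,5,5,8a-tetramethyl-4a,5,6,7,8,8a-hexahydronaphthalen-1(4H)-one | CC1=CC[C@H]2C(C)(C)CCC[C@]2(C)C1=O | intermediate
12 | 9β-allylic alcohol derived from 11 | CC1=CC[C@H]2C(C)(C)CCC[C@]2(C)[C@H]1O | intermediate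
13 | saturated 9β-alcohol, 8β-methyl | C[C@H]1CC[C@H]2C(C)(C)CCC[C@]2(C)[C@H]1O | intermediate
14 | (2S,4aS,8aS)-2,5,5,8a-tetramethyloctahydronaphthalen-1(2H)-one | C[C@H]1CC[C@H]2C(C)(C)CCC[C@]2(C)C1=O | intermediate
15 | 2,4,5-trihydroxybenzaldehyde | O=Cc1cc(O)c(O)cc1O | starting material
16 | 4,5-bis(allyloxy)-2-hydroxybenzaldehyde | O=Cc1cc(OCC=C)c(OCC=C)cc1O | intermediate
17 | 4,5-bis(allyloxy)-2-{[2-(trimethylsilyl)ethoxy]methoxy}benzaldehyde | O=Cc1cc(OCC=C)c(OCC=C)cc1OCOCC[Si](C)(C)C | intermediate
18 | (4,5-bis(allyloxy)-2-{[2-(trimethylsilyl)ethoxy]methoxy}phenyl)methanol | OCc1cc(OCC=C)c(OCC=C)cc1OCOCC[Si](C)(C)C | intermediate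
19 | methanesulfonate of 18 | CS(=O)(=O)OCc1cc(OCC=C)c(OCC=C)cc1OCOCC[Si](C)(C)C | intermediate
20 | 1,2-bis(allyloxy)-4-(chloromethyl)-5-{[2-(trimethylsilyl)ethoxy]methoxy}benzene | ClCc1cc(OCC=C)c(OCC=C)cc1OCOCC[Si](C)(C)C | intermediate
21 | benzylmagnesium chloride derived from 20 | Cl[Mg]Cc1cc(OCC=C)c(OCC=C)cc1OCOCC[Si](C)(C)C | intermediate
22 | tertiary alcohol, 9β-OH, 9α-arylmethyl, 8β-methyl | C[C@H]1CC[C@H]2C(C)(C)CCC[C@]2(C)[C@]1(O)Cc1cc(OCC=C)c(OCC=C)cc1OCOCC[Si](C)(C)C | intermediate
23 | chlorosulfite ester of 22 | C[C@H]1CC[C@H]2C(C)(C)CCC[C@]2(C)[C@]1(OS(=O)Cl)Cc1cc(OCC=C)c(OCC=C)cc1OCOCC[Si](C)(C)C | intermediate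
24 | (E)-styrene, 2'-O-SEM, 4',5'-bis(allyl) ether | C[C@H]1CC[C@H]2C(C)(C)CCC[C@]2(C)/C1=C/c1cc(OCC=C)c(OCC=C)cc1OCOCC[Si](C)(C)C | intermediate
25 | (E)-styrene, free 2'-phenol, 4',5'-bis(allyl) ether | C[C@H]1CC[C@H]2C(C)(C)CCC[C@]2(C)/C1=C/c1cc(OCC=C)c(OCC=C)cc1O | intermediate
26 | 3'-formyl derivative of 25 | C[C@H]1CC[C@H]2C(C)(C)CCC[C@]2(C)/C1=C/c1cc(OCC=C)c(OCC=C)c(C=O)c1O | intermediate
27 | 2'-O-sulfate of 26 (acid form) | C[C@H]1CC[C@H]2C(C)(C)CCC[C@]2(C)/C1=C/c1cc(OCC=C)c(OCC=C)c(C=O)c1OS(=O)(=O)O | intermediate
28 | 2-formyl-3,4-dihydroxy-6-{(E)-[(2S,4aS,8aS)-2,5,5,8a-tetramethyloctahydronaphthalen-1(2H)-ylidene]methyl}phenyl hydrogen sulfate | C[C@H]1CC[C@H]2C(C)(C)CCC[C@]2(C)/C1=C/c1cc(O)c(O)c(C=O)c1OS(=O)(=O)O | target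

Total step count: 18. Longest linear sequence: 14 steps (steps 1–8, then 13–18); steps 9–12 build the arene fragment in parallel.

Steps most likely to fail

Step 3. Hydrogen-atom transfer may fail to discriminate among the three alkenes, or the C4 radical may be capped by hydrogen before it cyclises. The fallback makes the same radical by halogen abstraction, so that no metal hydride meets the enone or the acrylate. Setting out from 7, ionic Markovnikov addition of HBr (33 % in AcOH, 0 °C, short contact) to the isopropenyl group should give the tertiary bromide F1. Slow addition of Bu3SnH/AIBN to F1 in refluxing toluene (tin-hydride Giese cyclisation) should then close the same C3–C4 bond, and the route is rejoined at 8.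

Step 13. The carbonyl is flanked by the quaternary C10 and the axial C8 methyl, so addition may be slow. Enolisation (with epimerisation of the returned ketone) and self-coupling of the electron-rich benzyl halide could then take over. The fallback replaces addition–elimination by a direct carbonyl olefination. Setting out from 21 and 14, two equivalents of 21 with Cp2TiCl2 (THF, 0 °C) should give the bis(arylmethyl)titanocene F2. Warming F2 with 14 in toluene at about 55 °C releases a non-basic titanium benzylidene (Petasis-type olefination) that converts C9=O directly into the C9=C11 alkene, with the arene expected on the less crowded C8 side. The route is rejoined at 24, so step 14 is bypassed as well.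

Step 7. Anchoring of the free hydroxyl on the catalyst surface may erode facial selectivity, or the double bond may migrate with loss of control at C8. The fallback relies on steric shielding by a non-coordinating group. Setting out from 12, silylation (TBSOTf, 2,6-lutidine, CH2Cl2) should give the 9β-silyl ether F3. Its bulky β-oriented silyloxy group reinforces the C10 methyl in closing the β face. Hydrogenation (H2, Rh/Al2O3, EtOAc) should give the saturated 8β-methyl silyl ether F4, and Bu4NF in THF returns the route to 13.

Further compounds
F1 | step 3 | tertiary bromide: 7 with the isopropenyl group replaced by 2-bromopropan-2-yl | CC1=CC[C@@H](C(C)(C)Br)[C@](C)(CC(=C)C(=O)OC)C1=O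
F2 | step 13 | bis(cyclopentadienyl)bis{[4,5-bis(allyloxy)-2-{[2-(trimethylsilyl)ethoxy]methoxy}phenyl]methyl}titanium | [CH2-]c1cc(OCC=C)c(OCC=C)cc1OCOCC[Si](C)(C)C.[CH2-]c1cc(OCC=C)c(OCC=C)cc1OCOCC[Si](C)(C)C.[CH-]1C=CC=C1.[CH-]1C=CC=C1.[Ti+4]
F3 | step 7 | 9β-tert-butyldimethylsilyl ether of 12 | CC1=CC[C@H]2C(C)(C)CCC[C@]2(C)[C@H]1O[Si](C)(C)C(C)(C)C
F4 | step 7 | 9β-tert-butyldimethylsilyl ether of 13 (8β-methyl) | C[C@H]1CC[C@H]2C(C)(C)CCC[C@]2(C)[C@H]1O[Si](C)(C)C(C)(C)C
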